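**Retrosynthetic overview**
- Feature: the ester carbonyl carbon C1 carries the oxygen of the unbranched C25 chain. It is separated from the ipso carbon of the benzene ring only by the two methylene carbons C2 and C3 (aryl–CH2–CH2–C(=O)–O–alkyl).
- Cutting C1–C2 and C1–O together turns C1 into carbon monoxide, C2/C3 into the vinyl group of a 4-oxygenated styrene, and the alkoxy half into 1-pentacosanol. In the forward direction this is an anti-Markovnikov hydroalkoxycarbonylation.
- The phenol oxygen is carried as its acetate, which makes the styrene less sensitive to the acid co-catalyst. The acetate is removed last by chemoselective aminolysis.
- No ring is formed, because the benzene ring comes with the styrene, and the target has no stereocentre.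

Key step: step 1

Assumption: 1-pentacosanol is taken as a catalogue compound of speciality lipid suppliers. As the costly component, it is made the limiting reagent of the carbonylation.

**Step 1**
Reactants: 1 4-acetoxystyrene; 2 carbon monoxide; 3 1-pentacosanol
Product: 4 pentacosyl 3-(4-acetoxyphenyl)propanoate
Conditions: Pd(OAc)2 (1 mol%), 1,2-bis(di-tert-butylphosphinomethyl)benzene (4 mol%), MsOH (8 mol%), BHT (0.5 mol%), CO (20 bar), dry toluene, 90 °C; 1 (1.3 equiv), 3 limiting
Reagents that add atoms: carbon monoxide 2, [C-]#[O+]; 1-pentacosanol 3, CCCCCCCCCCCCCCCCCCCCCCCCCO (both are the reactants named above)
Why: Pd(OAc)2, the diphosphine and MsOH should give in situ a cationic chelated hydride of divalent palladium, which adds reversibly across the vinyl group of 1 to give an equilibrating pair of branched (benzylic) and linear (2-arylethyl) palladium alkyls. The four tert-butyl groups and the wide bite angle of the chelate crowd the metal, so CO insertion (forming C1–C2) and above all the rate-limiting alcoholysis by 3 (forming C1–O and returning the hydride) should run faster through the linear acyl. The closest known reaction type is the palladium-catalysed linear-selective hydroalkoxycarbonylation (hydroesterification) of vinylarenes and 1-alkenes with this same ligand and a sulfonic acid. No ring closes and no stereocentre is created. The selectivity needed is linear over branched; it comes from the ligand rather than the substrate, is helped by a fairly high temperature and modest CO pressure that keep the two alkyls in equilibrium, and the substrate contributes only through its acetate, which makes the arene a poorer donor than a free phenol or an ether and so weakens benzylic stabilisation and slows acid-induced cationic oligomerisation. Attack of 3 on the acyl palladium rather than on the aryl acetate is favoured by holding the free acid to a few mol% (the excess basic phosphine buffers most of it), by working dry in toluene, and by keeping 3 as the limiting component.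

**Step 2**
Reactants: 4 pentacosyl 3-(4-acetoxyphenyl)propanoate
Product: 5 pentacosyl 3-(4-hydroxyphenyl)propanoate (target)
Conditions: pyrrolidine (3 equiv), THF, 35 °C; then wash with 1 M aq. citric acid
Reagents that add atoms: none
Why: This is a chemoselective aminolysis in which the aryl acetate, an activated ester with a phenoxide leaving group, should be attacked by the secondary amine far faster than the unactivated primary alkyl propanoate, while the alcohol-free THF dissolves the waxy substrate (aqueous alcohols would not) and rules out exchange of the pentacosyl group.

**Compound list**
1 | 4-acetoxystyrene (4-ethenylphenyl acetate) | C=Cc1ccc(OC(C)=O)cc1 | starting material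
2 | carbon monoxide | [C-]#[O+] | starting material
3 | 1-pentacosanol | CCCCCCCCCCCCCCCCCCCCCCCCCO | starting material
4 | pentacosyl 3-(4-acetoxyphenyl)propanoate | CCCCCCCCCCCCCCCCCCCCCCCCCOC(=O)CCc1ccc(OC(C)=O)cc1 | intermediate
5 | pentacosyl 3-(4-hydroxyphenyl)propanoate | CCCCCCCCCCCCCCCCCCCCCCCCCOC(=O)CCc1ccc(O)cc1 | target

Total step count: 2
Longest linear sequence: 2

**Steps most likely to fail** (the route has only two steps, so both are ranked, the riskier first)

1. **Step 1.**
   - Linear over branched regioselectivity may be insufficient, and regioisomers are hard to separate on a C25 ester.
   - The acid may trigger oligomerisation of the styrene.
   - Acyl transfer from the aryl acetate to the alcohol would consume the limiting component.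
   - Alcoholysis of the acyl palladium may be sluggish because the alcohol is present only in stoichiometric amount.
   - Fallback: the carbonylation is abandoned and C1 is bought inside the acid. Starting from 3, a Fischer esterification is run with commercial 3-(4-hydroxyphenyl)propanoic acid (catalytic p-TsOH·H2O, toluene, reflux with a Dean–Stark trap). Under these conditions the phenol should not be acylated, so no protecting group is needed. The fallback rejoins the route directly at 5, step 2 becomes unnecessary, and no compound outside the list is made (F0).

2. **Step 2.**
   - Conversion may be incomplete because the wax ester dissolves poorly or gels at mild temperature.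
   - If the reaction is forced, aminolysis of the alkyl ester may compete.
   - Fallback: the phenol protecting group is changed to one that is removed without any nucleophile. Starting from 3 (with 2), the carbonylation of step 1 is run on commercial 4-benzyloxystyrene, with the free acid kept even lower because this styrene is more electron-rich. This should give pentacosyl 3-(4-benzyloxyphenyl)propanoate F1. Hydrogenolysis of the benzyl ether (H2 at 1 atm, 10% Pd/C, THF/EtOAc, 40 °C) leaves the alkyl ester untouched and rejoins the route at 5.

**Further compounds**
F0 | step 1 | none | none
F1 | step 2 | pentacosyl 3-(4-benzyloxyphenyl)propanoate | CCCCCCCCCCCCCCCCCCCCCCCCCOC(=O)CCc1ccc(OCc2ccccc2)cc1
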